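## Structural features

The target, C24H14O11, is a flat, achiral phlorotannin of the fucofuroeckol type made of four oxygenated benzene rings. Ring A and ring B are the two benzo rings of a dibenzo-1,4-dioxin, ring B is also one half of a dibenzofuran whose other half is ring C, and ring D is a 3,5-dihydroxyphenyl group bound to ring A through an ether oxygen. There is no stereocentre, so no stereocentres stand next to each other; the only one met on the way is the carbinol carbon of a racemic cyclobutenone, and the key step erases it. Going round ring A, the carbons are: the ring D ether carbon, a hydroxyl carbon, the single CH, a second hydroxyl carbon and the two dioxin carbons. The dioxin oxygen next to the second hydroxyl carbon is bound to C1 of the dibenzofuran (the bay carbon beside the C9 oxygen), and the dioxin oxygen next to the ring D ether carbon is bound to C2. Fragile elements are the seven free phenols on electron-rich rings (air oxidation, hence alkyl ethers until the last step) and, among the intermediates, the cyclobutenone, the acid-labile enol ether and any para-dihydroxy form of ring A, which would oxidise to a quinone. The real difficulty is twofold: five neighbouring oxygens on ring A have five different fates and must be told apart, and the dioxin must be fused in one orientation onto C1/C2 of the dibenzofuran through two diaryl ether bonds that each have substituents on all four ortho positions. The key step uses the fact that four ring A carbons (ring D ether carbon, both dioxin carbons, one hydroxyl carbon) are the four carbons of squaric acid, each already bearing its oxygen, while the other hydroxyl carbon and the CH are a 1-alkoxyvinyl unit. The para pair formed by the dioxin carbon bound to C1 and the hydroxyl carbon next to the ring D ether corresponds to the carbinol and carbonyl carbons of a 4-oxycyclobutenone.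

## Logic of the disconnections

26 from 25. Six O–CH3 bonds and one O–CH2CH3 bond are cut, so that every phenol stays masked until the end. The gain is an air-stable, chromatographable penultimate compound. The demand is a single Lewis-acid dealkylation that removes seven alkyl groups without touching diaryl ether, dioxin or furan C–O bonds.

25 from 24. The dioxin C–O bond between C2 of the dibenzofuran and the ring A oxygen next to the ring D ether carbon is cut. This leaves a ring closure through a six-membered transition ring as the second, easier of the two ether formations. The forward step needs a free phenol beside the first ether bond and a bromide at C2.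

24 from 23. The O–CH(CH3)2 bond is cut. The isopropyl group is the one alkyl group that a boron trihalide removes in the presence of methyl and ethyl ethers, which keeps this oxygen distinct from all others. The demand is chemoselective cleavage of a secondary alkyl ether.

23 from 15 and 22. The ether bond between C1 of the dibenzofuran and the ring A oxygen flanked by the ethoxy and isopropoxy carbons is cut. This divides the molecule into a ring A/D half and a ring B/C half of similar size. The forward step is the hardest bond formation of the route: a copper-catalysed etherification with substituents on all four ortho positions, which must use the C–I bond of 22 and leave its C–Br bond.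

15 from 13 (through 14). One O–CH3 and one O–Si bond are exchanged. The phenol that the ring expansion leaves free is capped and the para oxygen, masked from the start, is then uncovered. The demand is only that excess alkylating agent is gone before fluoride is added.

13 from 10. The ring A C–C bond between the CH and the neighbouring hydroxyl carbon is cut; in the reverse sense the four-membered ring is re-formed between that hydroxyl carbon (as carbonyl) and the para oxygenated carbon (as carbinol). This removes ring A altogether and reduces its five oxygens to those of a squarate diester plus one enol ether. The forward step must open the cyclobutenone with the oxygen substituent turning outward so that the vinyl group meets the ketene.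

10 from 6 and 7. The C–C bond between the carbinol carbon and the vinyl carbon, and the O–Si bond, are cut. The ethoxyvinyl unit becomes a metallated enol ether and the ring a mixed squarate diester. The demand is 1,2-addition to one of two similar carbonyl groups, the one conjugated with the aryloxy group.

6 from 2, 3 and 4, and 2 from 1. Two C–O bonds at the squarate ring are cut. The hindered ether between ring A and ring D is thereby made as a vinylogous ester, by addition–elimination and not by arylation. The demand is stepwise substitution of two chlorides by two different oxygen nucleophiles.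

22 from 20, 20 from 19, 19 from 18. The C–Br bond at C2 is traced to an amino group, the C–I bond at C1 to the C–H ortho to that amino group, and the amino group to a nitro group. One nitrogen substituent thus places both halogens. The demands are iodination on the aniline ring and not on ring C, and a diazonium substitution next to an iodide.

18 from 17. The biaryl bond C9a–C9b is cut, which reduces the dibenzofuran to a diaryl ether. The forward step is a double C–H coupling that must choose the unhindered C–H of the nitro ring.

17 from 4 and 16. The diaryl ether C–O bond is cut, giving two commercial arenes. The nitro group para to fluorine secures the substitution.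

## Other disconnections considered

Alternative 1: The cut runs through the furan ring: the O–C bond to C4a and the C–C bond to C9b are broken, ring B becoming an aryne and ring C a cyclic 1,3-diketone ylide.
- Forward step: fluoride would release the aryne from the silylaryl triflate A2. The enolate oxygen of the iodonium ylide A3 would add to the aryne carbon remote from the dioxole oxygen, and the ylide carbon would bond to the other aryne carbon with loss of the iodine leaving group, giving the dihydrodibenzofuranone A1.
- In favour: two bonds and a ring form in one metal-free step, and ring C arrives as a vinylogous ester that is not nucleophilic. The oxygens at C1 and C2, the bay oxygen included, are present from the start as a methylenedioxy group. On this point the alternative is better than the chosen plan, which must iodinate the bay carbon and form its C–O bond late.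
- Against: A1 holds ring B as a masked catechol, so the dioxin would have to be closed with ring B as double nucleophile and ring A as a 1,2-dielectrophile. A ring A with two neighbouring leaving groups among five oxygenated carbons is not what squarate chemistry delivers. Ring C would still have to be dehydrogenated without eliminating its silyloxy group, and A2 is a multistep target of its own.
- Comparison: structurally it solves rings B/C and leaves ring A, the harder ring, open. Mechanistically its regiochemistry rests on the inductive bias of an alkoxy aryne, that of the chosen key step on torquoselectivity; both are precedented. In step count it should be longer than the five steps to 22.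

Alternative 2: One C–C bond of ring D is cut, so that ring D is made last from the 4-aryloxy-6-methyl-2-pyranone A5.
- Forward step: methoxide would open the lactone and the methyl ketone enolate would close onto the ester, turning the pyranone into the resorcinol ring of A4.
- In favour: the two ring D hydroxyls emerge free, so two fewer ethers remain for the final dealkylation; on this point the alternative is better. No electron-rich ring D is present while the ketene is generated.
- Against: it is a strong-base step late in the synthesis. Methoxide can also add to the aryloxy-bearing carbon of the pyranone and expel the core phenoxide of A6, undoing the attachment. A5 requires the hindered core phenol A6 to be joined to a pyranone first, and the construction of ring A is not addressed at all.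
- Comparison: both plans make the hindered ring A–ring D ether as a vinylogous ester, so they are equal there. The chosen plan obtains ring D from commercial 4 with no dedicated step, whereas the alternative adds at least two. The alternative is an ionic condensation, the chosen key step a pericyclic cascade.

Alternative 3: The ring C bond between the biaryl carbon and the carbon that will carry the furan oxygen is cut, ring C unfolding to the triketide ester A8.
- Forward step: base would condense the benzylic carbon of A8 onto the ester carbonyl and the resulting triketone would tautomerise to the 2-arylphloroglucinol A7.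
- In favour: all three ring C oxygens come from carbonyl groups, so no electrophilic substitution on an electron-rich ring is needed. The symmetric phloroglucinol can close the furan through either flanking hydroxyl. On regiochemical simplicity for ring C it is better than the chosen plan, and like the chosen key step it forms one C–C bond and aromatises by tautomerisation, so the two are equal in bond economy at that step.
- Against: 3,5-dioxo esters tend to lactonise through the enol oxygen or to cyclise by aldol pathways. The benzylic carbon is the least acidic carbon acid of A8 and is flanked by two ortho substituents. A7 still needs debenzylation and dehydrative furan closure, and it again presents ring B as a catechol, which forces ring A to be the electrophile.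
- Comparison: assembling A8 and closing the furan should take more steps than the two that lead from 4 and 16 to 18.

Key step: step 4

Remark (assumption): the tertiary hydroxyl of the cyclobutenone is carried as its tert-butyldimethylsilyl ether. This is a change of protecting group only; the skeleton, the bond formed and the ring closed in the key step are unchanged, and the unprotected carbinol and hydroquinone appear as F1 and F3. It lets the two para oxygens of ring A leave the key step already differentiated and avoids an oxidisable hydroquinone. Dibenzofuran positions are numbered C1–C4, C4a, O5, C5a, C6–C9, C9a, C9b.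

## Route

Step 1
Reactants: 1 squaric acid
Product: 2 3,4-dichlorocyclobut-3-ene-1,2-dione
Conditions: SOCl2, DMF (cat.), toluene, reflux
Reagents that add atoms: thionyl chloride, O=S(Cl)Cl
Why: Vilsmeier-type activation converts both vinylogous acid hydroxyls into chlorides (vinylogous acid chloride formation), giving the standard doubly electrophilic squaric acid equivalent.

Step 2
Reactants: 2 3,4-dichlorocyclobut-3-ene-1,2-dione; 3 propan-2-ol; 4 3,5-dimethoxyphenol
Product: 6 3-(3,5-dimethoxyphenoxy)-4-(propan-2-yloxy)cyclobut-3-ene-1,2-dione, via chloro ester 5 (not isolated)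
Conditions: 3 (1.0 equiv), CH2Cl2, 0 °C → rt; then 4, Et3N, −40 → 0 °C
Reagents that add atoms: none
Why: Two successive addition–elimination reactions at the vinylogous acid chloride carbons; the first alkoxy group donates into the ring and slows a second alcoholysis, and the phenol is then delivered as its ammonium phenoxide at low temperature so that O-acylation should outrun Friedel–Crafts attack by its ring carbons.

Step 3
Reactants: 6 3-(3,5-dimethoxyphenoxy)-4-(propan-2-yloxy)cyclobut-3-ene-1,2-dione; 7 ethyl vinyl ether
Product: 10 4-[(tert-butyldimethylsilyl)oxy]-2-(3,5-dimethoxyphenoxy)-4-(1-ethoxyethenyl)-3-(propan-2-yloxy)cyclobut-2-en-1-one (racemic), via 1-ethoxyvinyllithium 8 (not isolated), via lithium alkoxide 9 (not isolated)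
Conditions: 7 (excess), t-BuLi, THF, −78 → 0 °C; then 6, THF, −78 °C; then TBSOTf, −78 → −20 °C; Et3N, aq. NaHCO3
Reagents that add atoms: tert-butyldimethylsilyl trifluoromethanesulfonate, CC(C)(C)[Si](C)(C)OS(=O)(=O)C(F)(F)F
Why: α-Lithiation of the vinyl ether gives the acyl-anion equivalent 8, which should add 1,2 to the more electrophilic carbonyl of 6, the one conjugated through the ring double bond with the weakly donating aryloxy group (the other carbonyl is the better-stabilised vinylogous isopropyl ester). The carbinol stereocentre forms as a racemate, which is of no consequence, and alkoxide 9 is silylated in the same flask.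

Step 4
Reactants: 10 4-[(tert-butyldimethylsilyl)oxy]-2-(3,5-dimethoxyphenoxy)-4-(1-ethoxyethenyl)-3-(propan-2-yloxy)cyclobut-2-en-1-one (racemic)
Product: 13 4-[(tert-butyldimethylsilyl)oxy]-2-(3,5-dimethoxyphenoxy)-5-ethoxy-3-(propan-2-yloxy)phenol, via dienylketene 11 (not isolated), via cyclohexadienone 12 (not isolated)
Conditions: toluene (degassed, about 0.02 M), 110 °C, Ar, base-washed glassware
Reagents that add atoms: none
Why: This is a Moore rearrangement: on heating, the bond between the carbonyl carbon and the silyloxy-bearing carbon breaks by thermal conrotatory 4π electrocyclic ring opening, and the silyloxy group, being a donor, turns outward, which places the 1-ethoxyvinyl group cis to the new ketene in 11. The triene formed by the ketene C=C, the former ring double bond and the vinyl group then closes by thermal 6π electrocyclisation, the electrophilic ketene carbon bonding to the nucleophilic enol ether CH2; this is the only skeletal bond formed and it closes ring A as cyclohexadienone 12. Enolisation aromatises 12 to phenol 13. The closest known reaction type is the thermolysis of 4-alkenyl- or 4-aryl-4-hydroxy-, alkoxy- or silyloxycyclobutenones from squarate esters to hydroquinones and their monoethers. No stereocentre is created and the racemic carbinol centre of 10 is destroyed. The step needs torquoselectivity (oxygen out, vinyl in), which the oxygen substituent on the sp3 carbon secures, and it needs the ketene to choose the vinyl terminus over the electron-rich ring D, which the cis geometry and the nucleophilicity of the enol ether carbon secure. Each squarate carbon keeps its own oxygen, so the hydroxyl from the ketene carbonyl emerges free while the para oxygen stays silylated.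

Step 5
Reactants: 13 4-[(tert-butyldimethylsilyl)oxy]-2-(3,5-dimethoxyphenoxy)-5-ethoxy-3-(propan-2-yloxy)phenol
Product: 15 3-(3,5-dimethoxyphenoxy)-6-ethoxy-4-methoxy-2-(propan-2-yloxy)phenol, via methyl ether 14 (not isolated)
Conditions: MeI, K2CO3, acetone, rt; filtration and evaporation; then TBAF, THF, 0 °C; aq. NH4Cl
Reagents that add atoms: iodomethane, CI
Why: Williamson methylation of the only free phenol, then fluoride cleavage of the aryl silyl ether once excess iodomethane has been removed; this caps the ring A hydroxyl next to the ring D ether and frees the hydroxyl flanked by ethoxy and isopropoxy for the first diaryl ether bond.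

Step 6
Reactants: 4 3,5-dimethoxyphenol; 16 4-fluoro-2-methoxy-1-nitrobenzene
Product: 17 4-(3,5-dimethoxyphenoxy)-2-methoxy-1-nitrobenzene
Conditions: K2CO3, DMF, 80 °C
Reagents that add atoms: none
Why: Nucleophilic aromatic substitution (SNAr) of the fluoride para to the nitro group by the phenoxide.

Step 7
Reactants: 17 4-(3,5-dimethoxyphenoxy)-2-methoxy-1-nitrobenzene
Product: 18 3,7,9-trimethoxy-2-nitrodibenzo[b,d]furan
Conditions: Pd(OAc)2 (5 mol%), K2CO3 (10 mol%), PivOH, air, 120 °C
Reagents that add atoms: none
Why: Intramolecular oxidative (dehydrogenative) biaryl coupling of a diaryl ether by divalent palladium with air as terminal oxidant, a known route to dibenzofurans. On the nitro ring the C–H para to methoxy is far less hindered than the one between methoxy and the ether oxygen, and the two ortho C–H positions of the dimethoxyphenoxy ring are equivalent, so one regioisomer is expected.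

Step 8
Reactants: 18 3,7,9-trimethoxy-2-nitrodibenzo[b,d]furan
Product: 19 3,7,9-trimethoxydibenzo[b,d]furan-2-amine
Conditions: H2 (1 atm), Pd/C, EtOAc–MeOH, rt
Reagents that add atoms: none
Why: Catalytic hydrogenation of an aromatic nitro group to the aniline; no other reducible group is present.

Step 9
Reactants: 19 3,7,9-trimethoxydibenzo[b,d]furan-2-amine
Product: 20 1-iodo-3,7,9-trimethoxydibenzo[b,d]furan-2-amine
Conditions: BnMe3N+ ICl2− (1.05 equiv), CaCO3, CH2Cl2–MeOH, rt
Reagents that add atoms: benzyltrimethylammonium dichloroiodate, C[N+](C)(C)Cc1ccccc1.Cl[I-]Cl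
Why: Electrophilic aromatic iodination directed by the free amino group, whose para position (C4a) and one ortho position (C3) are blocked, leaving C1. The dichloroiodate salt in buffered CH2Cl2–MeOH iodinates anilines but needs a Lewis acid for aryl ethers, which should spare ring C.

Step 10
Reactants: 20 1-iodo-3,7,9-trimethoxydibenzo[b,d]furan-2-amine
Product: 22 2-bromo-1-iodo-3,7,9-trimethoxydibenzo[b,d]furan, via diazonium bromide 21 (not isolated)
Conditions: NaNO2, 48% aq. HBr, MeCN, 0 °C; then CuBr (cat.), 0 → 60 °C
Reagents that add atoms: hydrobromic acid, Br
Why: Sandmeyer reaction: diazotisation, then replacement of N2 by bromide catalysed by monovalent copper; the diazonium group is para to an ether oxygen and should form cleanly at 0 °C.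

Step 11
Reactants: 15 3-(3,5-dimethoxyphenoxy)-6-ethoxy-4-methoxy-2-(propan-2-yloxy)phenol; 22 2-bromo-1-iodo-3,7,9-trimethoxydibenzo[b,d]furan
Product: 23 2-bromo-1-[3-(3,5-dimethoxyphenoxy)-6-ethoxy-4-methoxy-2-(propan-2-yloxy)phenoxy]-3,7,9-trimethoxydibenzo[b,d]furan
Conditions: CuI (20 mol%), picolinic acid (40 mol%), K3PO4, DMSO, 90–100 °C, Ar
Reagents that add atoms: none
Why: Ullmann diaryl ether synthesis (copper-catalysed O-arylation of a phenol). The C–I bond should react before the more electron-rich, doubly flanked C–Br bond, and the picolinic acid system is the one known to tolerate ortho substituents on both partners.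

Step 12
Reactants: 23 2-bromo-1-[3-(3,5-dimethoxyphenoxy)-6-ethoxy-4-methoxy-2-(propan-2-yloxy)phenoxy]-3,7,9-trimethoxydibenzo[b,d]furan
Product: 24 2-[(2-bromo-3,7,9-trimethoxydibenzo[b,d]furan-1-yl)oxy]-6-(3,5-dimethoxyphenoxy)-3-ethoxy-5-methoxyphenol
Conditions: BCl3, CH2Cl2, −78 → 0 °C; aq. NaHCO3
Reagents that add atoms: none
Why: Lewis acid dealkylation: BCl3 cleaves a secondary alkyl aryl ether far faster than methyl or ethyl ethers, and the isopropoxy oxygen is the one flanked by two ether oxygens that can chelate boron.

Step 13
Reactants: 24 2-[(2-bromo-3,7,9-trimethoxydibenzo[b,d]furan-1-yl)oxy]-6-(3,5-dimethoxyphenoxy)-3-ethoxy-5-methoxyphenol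
Product: 25 hexamethyl monoethyl ether of 26 (3,5-dimethoxyphenoxy on ring A, OMe on the ring A carbon next to it, OEt on the ring A carbon beyond the CH, OMe at C3, C7 and C9 of the dibenzofuran part)
Conditions: CuI (20 mol%), N,N-dimethylglycine hydrochloride, Cs2CO3, 1,4-dioxane, 110 °C, Ar, high dilution
Reagents that add atoms: none
Why: Intramolecular Ullmann etherification; the phenoxide displaces the neighbouring aryl bromide through a six-membered transition ring, closing the 1,4-dioxin in the only orientation that the two preceding steps allow.

Step 14
Reactants: 25 hexamethyl monoethyl ether of 26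
Product: 26 target heptaphenol (3,5-dihydroxyphenoxy on ring A, hydroxyls on the two ring A carbons flanking the CH, hydroxyls at C3, C7 and C9 of the dibenzofuran part, dioxin oxygens on C1 and C2)
Conditions: BBr3 (excess), CH2Cl2, −78 °C → rt; MeOH, then H2O; Ar
Reagents that add atoms: none
Why: Exhaustive BBr3 cleavage of the six methyl ethers and the ethyl ether; diaryl ether, dioxin and furan C–O bonds are not attacked, and the polyphenol should be isolated under argon.

## Compound list

1 | squaric acid (3,4-dihydroxycyclobut-3-ene-1,2-dione) | O=C1C(O)=C(O)C1=O | starting material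
2 | 3,4-dichlorocyclobut-3-ene-1,2-dione | O=C1C(Cl)=C(Cl)C1=O | intermediate
3 | propan-2-ol | CC(C)O | starting material
4 | 3,5-dimethoxyphenol | COc1cc(O)cc(OC)c1 | starting material
5 | 3-chloro-4-(propan-2-yloxy)cyclobut-3-ene-1,2-dione | CC(C)OC1=C(Cl)C(=O)C1=O | intermediate
6 | 3-(3,5-dimethoxyphenoxy)-4-(propan-2-yloxy)cyclobut-3-ene-1,2-dione | CC(C)OC1=C(Oc2cc(OC)cc(OC)c2)C(=O)C1=O | intermediate
7 | ethyl vinyl ether (ethoxyethene) | C=COCC | starting material
8 | 1-ethoxyvinyllithium | [Li]C(=C)OCC | intermediate
9 | lithium alkoxide of 2-(3,5-dimethoxyphenoxy)-4-(1-ethoxyethenyl)-4-hydroxy-3-(propan-2-yloxy)cyclobut-2-en-1-one (racemic) | [Li]OC1(C(=C)OCC)C(OC(C)C)=C(Oc2cc(OC)cc(OC)c2)C1=O | intermediate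
10 | 4-[(tert-butyldimethylsilyl)oxy]-2-(3,5-dimethoxyphenoxy)-4-(1-ethoxyethenyl)-3-(propan-2-yloxy)cyclobut-2-en-1-one (racemic) | C=C(OCC)C1(O[Si](C)(C)C(C)(C)C)C(OC(C)C)=C(Oc2cc(OC)cc(OC)c2)C1=O | intermediate
11 | dienylketene: 4-[(tert-butyldimethylsilyl)oxy]-2-(3,5-dimethoxyphenoxy)-5-ethoxy-3-(propan-2-yloxy)hexa-1,3,5-trien-1-one, ketene and ethoxyvinyl cis on the central double bond | O=C=C(Oc1cc(OC)cc(OC)c1)/C(OC(C)C)=C(/O[Si](C)(C)C(C)(C)C)C(=C)OCC | intermediate
12 | 4-[(tert-butyldimethylsilyl)oxy]-2-(3,5-dimethoxyphenoxy)-5-ethoxy-3-(propan-2-yloxy)cyclohexa-2,4-dien-1-one | O=C1CC(OCC)=C(O[Si](C)(C)C(C)(C)C)C(OC(C)C)=C1Oc1cc(OC)cc(OC)c1 | intermediate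
13 | 4-[(tert-butyldimethylsilyl)oxy]-2-(3,5-dimethoxyphenoxy)-5-ethoxy-3-(propan-2-yloxy)phenol | Oc1cc(OCC)c(O[Si](C)(C)C(C)(C)C)c(OC(C)C)c1Oc1cc(OC)cc(OC)c1 | intermediate
14 | tert-butyl[3-(3,5-dimethoxyphenoxy)-6-ethoxy-4-methoxy-2-(propan-2-yloxy)phenoxy]dimethylsilane | COc1cc(OCC)c(O[Si](C)(C)C(C)(C)C)c(OC(C)C)c1Oc1cc(OC)cc(OC)c1 | intermediate
15 | 3-(3,5-dimethoxyphenoxy)-6-ethoxy-4-methoxy-2-(propan-2-yloxy)phenol | COc1cc(OCC)c(O)c(OC(C)C)c1Oc1cc(OC)cc(OC)c1 | intermediate
16 | 4-fluoro-2-methoxy-1-nitrobenzene | COc1cc(F)ccc1[N+](=O)[O-] | starting material
17 | 4-(3,5-dimethoxyphenoxy)-2-methoxy-1-nitrobenzene | COc1cc(OC)cc(Oc2ccc([N+](=O)[O-])c(OC)c2)c1 | intermediate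
18 | 3,7,9-trimethoxy-2-nitrodibenzo[b,d]furan | COc1cc(OC)c2c(c1)oc1cc(OC)c([N+](=O)[O-])cc12 | intermediate
19 | 3,7,9-trimethoxydibenzo[b,d]furan-2-amine | COc1cc(OC)c2c(c1)oc1cc(OC)c(N)cc12 | intermediate
20 | 1-iodo-3,7,9-trimethoxydibenzo[b,d]furan-2-amine | COc1cc(OC)c2c(c1)oc1cc(OC)c(N)c(I)c12 | intermediate
21 | 1-iodo-3,7,9-trimethoxydibenzo[b,d]furan-2-diazonium bromide | COc1cc(OC)c2c(c1)oc1cc(OC)c([N+]#N)c(I)c12.[Br-] | intermediate
22 | 2-bromo-1-iodo-3,7,9-trimethoxydibenzo[b,d]furan | COc1cc(OC)c2c(c1)oc1cc(OC)c(Br)c(I)c12 | intermediate
23 | 2-bromo-1-[3-(3,5-dimethoxyphenoxy)-6-ethoxy-4-methoxy-2-(propan-2-yloxy)phenoxy]-3,7,9-trimethoxydibenzo[b,d]furan | COc1cc(OC)c2c(c1)oc1cc(OC)c(Br)c(Oc3c(OCC)cc(OC)c(Oc4cc(OC)cc(OC)c4)c3OC(C)C)c12 | intermediate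
24 | 2-[(2-bromo-3,7,9-trimethoxydibenzo[b,d]furan-1-yl)oxy]-6-(3,5-dimethoxyphenoxy)-3-ethoxy-5-methoxyphenol | COc1cc(OC)c2c(c1)oc1cc(OC)c(Br)c(Oc3c(OCC)cc(OC)c(Oc4cc(OC)cc(OC)c4)c3O)c12 | intermediate
25 | hexamethyl monoethyl ether of the target (benzofuro-fused dibenzo-1,4-dioxin; ring A: 3,5-dimethoxyphenoxy, OMe, CH, OEt; dibenzofuran part: 3,7,9-trimethoxy, dioxin oxygens on C1 and C2) | COc1cc(OC)cc(Oc2c(OC)cc(OCC)c3c2Oc2c(OC)cc4oc5cc(OC)cc(OC)c5c4c2O3)c1 | intermediate
26 | target heptaphenol CNP0256302.0 (benzofuro-fused dibenzo-1,4-dioxin; ring A: 3,5-dihydroxyphenoxy, OH, CH, OH; dibenzofuran part: 3,7,9-trihydroxy, dioxin oxygens on C1 and C2) | Oc1cc(O)cc(Oc2c(O)cc(O)c3c2Oc2c(O)cc4oc5cc(O)cc(O)c5c4c2O3)c1 | target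

## Step count and risks

Total step count: 14. Longest linear sequence: 9 steps (steps 1–5 and 11–14; the branch of steps 6–10 followed by 11–14 is equally long).

**Step 4 (key step).**
- What may go wrong: loss or transfer of the silyl group at 110 °C, and interception of the ketene (by traces of water or by acylation of the electron-rich ring D) before it closes. Hydrolysis of the enol ether on acidic surfaces would add to this, and the result would be oxidisable para-dihydroxy material.
- Fallback: setting out from 6 (with 7), the alkoxide 9 is quenched with aqueous NH4Cl to give the free carbinol 2-(3,5-dimethoxyphenoxy)-4-(1-ethoxyethenyl)-4-hydroxy-3-(propan-2-yloxy)cyclobut-2-en-1-one F1. This is thermolysed in toluene and the crude product is oxidised with Ag2O to the air-stable, purifiable quinone 2-(3,5-dimethoxyphenoxy)-5-ethoxy-3-(propan-2-yloxy)cyclohexa-2,5-diene-1,4-dione F2. Reduction with Na2S2O4 gives the hydroquinone 2-(3,5-dimethoxyphenoxy)-5-ethoxy-3-(propan-2-yloxy)benzene-1,4-diol F3, whose less hindered hydroxyl is methylated with one equivalent of MeI and K2CO3, coming back to the route at 15.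

**Step 11.**
- What may go wrong: slow C–O bond formation at the bay iodide, which is flanked by bromine and faces the C9 methoxy group, with a phenoxide that itself has two ortho substituents. Reductive deiodination and oxidation of the electron-rich phenoxide would then dominate.
- Fallback: the bond is made by nitro-activated nucleophilic aromatic substitution in place of copper catalysis, setting out from 19. Chlorination with N-chlorosuccinimide should give 1-chloro-3,7,9-trimethoxydibenzo[b,d]furan-2-amine F4. Oxidation of the amino group with dimethyldioxirane should give 1-chloro-3,7,9-trimethoxy-2-nitrodibenzo[b,d]furan F5. Phenol 15 with K2CO3 in DMSO should displace the chloride ortho to the nitro group to give 1-[3-(3,5-dimethoxyphenoxy)-6-ethoxy-4-methoxy-2-(propan-2-yloxy)phenoxy]-3,7,9-trimethoxy-2-nitrodibenzo[b,d]furan F6. BCl3 removes the isopropyl group to give 6-(3,5-dimethoxyphenoxy)-3-ethoxy-5-methoxy-2-[(3,7,9-trimethoxy-2-nitrodibenzo[b,d]furan-1-yl)oxy]phenol F7. Heating with K2CO3 in DMSO displaces the nitro group intramolecularly (the classical catechol/ortho-halonitroarene dioxin synthesis), coming back to the route at 25.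

**Step 9.**
- What may go wrong: iodination of ring C competing with substitution at the crowded C1, and oxidation of the electron-rich aniline by the iodinating agent.
- Fallback: setting out from 19, the smaller and faster electrophile N-bromosuccinimide at −78 °C should give 1-bromo-3,7,9-trimethoxydibenzo[b,d]furan-2-amine F8. A copper-catalysed aromatic Finkelstein exchange (CuI, N,N′-dimethylethylenediamine, NaI, 1,4-dioxane, 110 °C) then converts bromide to iodide, coming back to the route at 20.

**Step 3.**
- What may go wrong: addition to the other carbonyl group, or addition–elimination at the aryloxy-bearing carbon with loss of aryloxide, because the discrimination rests only on the different donor strength of isopropoxy and aryloxy.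
- Fallback: the regiochemistry is fixed by symmetry and by a position-specific ester exchange. Setting out from 2, two equivalents of 4 and Et3N give 3,4-bis(3,5-dimethoxyphenoxy)cyclobut-3-ene-1,2-dione F9. Addition of 8 and silylation as in step 3 give 4-[(tert-butyldimethylsilyl)oxy]-2,3-bis(3,5-dimethoxyphenoxy)-4-(1-ethoxyethenyl)cyclobut-2-en-1-one (racemic) F10. Only the aryloxy group on the β-carbon of the enone is a vinylogous ester; it is exchanged by 3 with a catalytic amount of NaOCH(CH3)2 in THF at 0 °C, coming back to the route at 10.

**Step 7.**
- What may go wrong: unproductive palladation at other positions and low turnover, because both ortho positions of the dimethoxyphenoxy ring are flanked by methoxy; some closure next to the methoxy group of the nitro ring is also possible.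
- Fallback: setting out from 4, SNAr with 1-bromo-2-fluoro-4-methoxy-5-nitrobenzene F11 (K2CO3, DMF) gives 1-bromo-2-(3,5-dimethoxyphenoxy)-4-methoxy-5-nitrobenzene F12. The bromide then fixes the site of ring closure in a direct arylation by zerovalent palladium (Pd(OAc)2, PCy3·HBF4, K2CO3, DMA, 130 °C), coming back to the route at 18.

## Further compounds

F1 | step 4 | 2-(3,5-dimethoxyphenoxy)-4-(1-ethoxyethenyl)-4-hydroxy-3-(propan-2-yloxy)cyclobut-2-en-1-one (racemic) | C=C(OCC)C1(O)C(OC(C)C)=C(Oc2cc(OC)cc(OC)c2)C1=O
F2 | step 4 | 2-(3,5-dimethoxyphenoxy)-5-ethoxy-3-(propan-2-yloxy)cyclohexa-2,5-diene-1,4-dione | O=C1C=C(OCC)C(=O)C(OC(C)C)=C1Oc1cc(OC)cc(OC)c1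
F3 | step 4 | 2-(3,5-dimethoxyphenoxy)-5-ethoxy-3-(propan-2-yloxy)benzene-1,4-diol | Oc1cc(OCC)c(O)c(OC(C)C)c1Oc1cc(OC)cc(OC)c1
F4 | step 11 | 1-chloro-3,7,9-trimethoxydibenzo[b,d]furan-2-amine | COc1cc(OC)c2c(c1)oc1cc(OC)c(N)c(Cl)c12
F5 | step 11 | 1-chloro-3,7,9-trimethoxy-2-nitrodibenzo[b,d]furan | COc1cc(OC)c2c(c1)oc1cc(OC)c([N+](=O)[O-])c(Cl)c12
F6 | step 11 | 1-[3-(3,5-dimethoxyphenoxy)-6-ethoxy-4-methoxy-2-(propan-2-yloxy)phenoxy]-3,7,9-trimethoxy-2-nitrodibenzo[b,d]furan | COc1cc(OC)c2c(c1)oc1cc(OC)c([N+](=O)[O-])c(Oc3c(OCC)cc(OC)c(Oc4cc(OC)cc(OC)c4)c3OC(C)C)c12
F7 | step 11 | 6-(3,5-dimethoxyphenoxy)-3-ethoxy-5-methoxy-2-[(3,7,9-trimethoxy-2-nitrodibenzo[b,d]furan-1-yl)oxy]phenol | COc1cc(OC)c2c(c1)oc1cc(OC)c([N+](=O)[O-])c(Oc3c(OCC)cc(OC)c(Oc4cc(OC)cc(OC)c4)c3O)c12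
F8 | step 9 | 1-bromo-3,7,9-trimethoxydibenzo[b,d]furan-2-amine | COc1cc(OC)c2c(c1)oc1cc(OC)c(N)c(Br)c12
F9 | step 3 | 3,4-bis(3,5-dimethoxyphenoxy)cyclobut-3-ene-1,2-dione | COc1cc(OC)cc(OC2=C(Oc3cc(OC)cc(OC)c3)C(=O)C2=O)c1
F10 | step 3 | 4-[(tert-butyldimethylsilyl)oxy]-2,3-bis(3,5-dimethoxyphenoxy)-4-(1-ethoxyethenyl)cyclobut-2-en-1-one (racemic) | C=C(OCC)C1(O[Si](C)(C)C(C)(C)C)C(Oc2cc(OC)cc(OC)c2)=C(Oc2cc(OC)cc(OC)c2)C1=O
F11 | step 7 | 1-bromo-2-fluoro-4-methoxy-5-nitrobenzene | COc1cc(F)c(Br)cc1[N+](=O)[O-]
F12 | step 7 | 1-bromo-2-(3,5-dimethoxyphenoxy)-4-methoxy-5-nitrobenzene | COc1cc(OC)cc(Oc2cc(OC)c([N+](=O)[O-])cc2Br)c1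
A1 | alternative 1 | 7-[(tert-butyldimethylsilyl)oxy]-3-methoxy-1,2-(methylenedioxy)-7,8-dihydrodibenzo[b,d]furan-9(6H)-one (racemic) | COc1cc2oc3c(c2c2OCOc12)C(=O)CC(O[Si](C)(C)C(C)(C)C)C3
A2 | alternative 1 | 7-methoxy-4-(trimethylsilyl)-1,3-benzodioxol-5-yl trifluoromethanesulfonate | COc1cc(OS(=O)(=O)C(F)(F)F)c([Si](C)(C)C)c2OCOc12
A3 | alternative 1 | phenyliodonium ylide of 5-[(tert-butyldimethylsilyl)oxy]cyclohexane-1,3-dione | CC(C)(C)[Si](C)(C)OC1CC(=O)C([I+]c2ccccc2)=C([O-])C1
A4 | alternative 2 | pentamethyl ether of the target with both ring D hydroxyls free | Oc1cc(O)cc(Oc2c(OC)cc(OC)c3c2Oc2c(OC)cc4oc5cc(OC)cc(OC)c5c4c2O3)c1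
A5 | alternative 2 | 4-aryloxy-6-methyl-2H-pyran-2-one carrying the pentamethylated ring A/B/C core on oxygen | Cc1cc(Oc2c(OC)cc(OC)c3c2Oc2c(OC)cc4oc5cc(OC)cc(OC)c5c4c2O3)cc(=O)o1
A6 | alternative 2 | pentamethylated ring A/B/C core phenol (free hydroxyl on the ring A carbon that carries ring D in the target) | Oc1c(OC)cc(OC)c2c1Oc1c(OC)cc3oc4cc(OC)cc(OC)c4c3c1O2
A7 | alternative 3 | 2-[5-(benzyloxy)-7-methoxy-1,3-benzodioxol-4-yl]benzene-1,3,5-triol | Oc1cc(O)c(-c2c(OCc3ccccc3)cc(OC)c3OCOc23)c(O)c1
A8 | alternative 3 | methyl 6-[5-(benzyloxy)-7-methoxy-1,3-benzodioxol-4-yl]-3,5-dioxohexanoate | COC(=O)CC(=O)CC(=O)Cc1c(OCc2ccccc2)cc(OC)c2OCOc12
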